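**Retrosynthetic overview**
1. Target 35 comes from bicyclic aldehyde 32 by oxidation of C1 (CHO to CO2H), desilylation, and oxidation of C5 (CHOH to C=O).
2. Both rings form at the same time. An endo intramolecular Diels–Alder reaction of tetraenal 31 makes C2–C10 and C3–C7, and 31 is released by Wittig olefination (C2=C3) of aldehyde 25.
3. The triene of 25 comes from the key fragment union. This is a Pd-catalysed hydro-dienylation that makes C8–C9 from alkyne 14 and dienylboronate 22.
4. Alkyne 14 comes from a Pd-catalysed allenylzinc addition (C5–C6) of mesylate 11 to aldehyde 8. C4 of aldehyde 8 is set by an Evans hydroxymethylation.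
5. Boronate 22 comes from Cu-catalysed ethylboration of enyne 20, which is made by Sonogashira coupling from phenylacetylene.

Assumption: carbon labels follow the open chain HO2C(C1)–C2(Et)=C3–C4(Et)–C5(O)–C6(Me)–C7=C8(Et)–C9=C10(Et)–C11=C12–Ph. The chiral auxiliary and the phosphine, silyl, boron, zinc and zirconium reagents count as reagents. Every other carbon source is numbered as a starting material.

**Step 1**
Reactants: 1 butanoyl chloride
Product: 2 (4S)-4-benzyl-3-butanoyl-1,3-oxazolidin-2-one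
Conditions: (S)-4-benzyl-2-oxazolidinone, Et3N, DMAP (10 mol %), CH2Cl2, 0 °C to rt
Reagents that add atoms: (S)-4-benzyl-2-oxazolidinone, O=C1OC[C@H](Cc2ccccc2)N1
Why: DMAP-catalysed N-acylation of the Evans auxiliary with an unhindered acid chloride is routine and creates no stereocentre.

**Step 2**
Reactants: 2 (4S)-4-benzyl-3-butanoyl-1,3-oxazolidin-2-one; 3 1,3,5-trioxane
Product: 5 (4S)-4-benzyl-3-[(2R)-2-(hydroxymethyl)butanoyl]-1,3-oxazolidin-2-one, via titanium (Z)-enolate 4 (not isolated)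
Conditions: TiCl4 (1.05 equiv), i-Pr2NEt (1.1 equiv), CH2Cl2, 0 °C; then 3 (1.2 equiv), TiCl4 (1.05 equiv), 0 °C; aq NH4Cl
Reagents that add atoms: titanium tetrachloride, Cl[Ti](Cl)(Cl)Cl (its atoms stay only in intermediate 4)
Why: In this Evans titanium-enolate hydroxymethylation (aldol-type addition to TiCl4-activated formaldehyde) the chelated Z-enolate is attacked on the face away from the benzyl group, which sets C4 as R.

**Step 3**
Reactants: 5 (4S)-4-benzyl-3-[(2R)-2-(hydroxymethyl)butanoyl]-1,3-oxazolidin-2-one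
Product: 6 (4S)-4-benzyl-3-[(2R)-2-{[(tert-butyldimethylsilyl)oxy]methyl}butanoyl]-1,3-oxazolidin-2-one
Conditions: TBSCl, imidazole, DMF, rt
Reagents that add atoms: tert-butyldimethylsilyl chloride, CC(C)(C)[Si](C)(C)Cl
Why: Standard silylation of a primary alcohol keeps the two CH2O arms at C4 different before the auxiliary is removed.

**Step 4**
Reactants: 6 (4S)-4-benzyl-3-[(2R)-2-{[(tert-butyldimethylsilyl)oxy]methyl}butanoyl]-1,3-oxazolidin-2-one
Product: 7 (2S)-2-{[(tert-butyldimethylsilyl)oxy]methyl}butan-1-ol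
Conditions: LiBH4, THF, 0 °C to rt
Reagents that add atoms: none
Why: Reductive cleavage of the N-acyl oxazolidinone with borohydride gives the primary alcohol without touching C4 or the silyl ether (the descriptor changes only through CIP ranking).

**Step 5**
Reactants: 7 (2S)-2-{[(tert-butyldimethylsilyl)oxy]methyl}butan-1-ol
Product: 8 (2R)-2-{[(tert-butyldimethylsilyl)oxy]methyl}butanal
Conditions: DMP, NaHCO3, CH2Cl2, 0 °C to rt, used at once
Reagents that add atoms: none
Why: Buffered Dess–Martin oxidation is neutral and fast, so the α-stereocentre C4 is not epimerised.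

**Step 6**
Reactants: 9 hex-3-yn-2-one
Product: 10 (2S)-hex-3-yn-2-ol
Conditions: Ru[(S,S)-TsDPEN](p-cymene) (0.5 mol %), i-PrOH, rt
Reagents that add atoms: none
Why: In Noyori asymmetric transfer hydrogenation of an ynone the alkynyl group plays the role of the aryl group, and the (S,S)-catalyst delivers the (S)-propargylic alcohol in high ee.

**Step 7**
Reactants: 10 (2S)-hex-3-yn-2-ol
Product: 11 (2S)-hex-3-yn-2-yl methanesulfonate
Conditions: MsCl, Et3N, CH2Cl2, –78 to 0 °C
Reagents that add atoms: methanesulfonyl chloride, CS(=O)(=O)Cl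
Why: O-Mesylation does not touch the C–O stereocentre.

**Step 8**
Reactants: 8 (2R)-2-{[(tert-butyldimethylsilyl)oxy]methyl}butanal; 11 (2S)-hex-3-yn-2-yl methanesulfonate
Product: 13 (2R,3R,4R)-1-[(tert-butyldimethylsilyl)oxy]-2-ethyl-4-methyloct-5-yn-3-ol (C4 R, C5 R, C6 R), via (M)-allenylzinc 12 (not isolated)
Conditions: Pd(OAc)2 (5 mol %), PPh3 (5 mol %), Et2Zn (3 equiv), THF, –78 to –20 °C; 1 M HCl
Reagents that add atoms: diethylzinc, CC[Zn]CC (its atoms stay only in intermediate 12)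
Why: In the Marshall Pd-catalysed allenylzinc addition, anti-SN2' oxidative addition, Pd-to-Zn exchange with retention and a cyclic SE2' transition state give net inversion at C6 and the anti C5/C6 relationship under reagent control, which here is matched with the Felkin preference (C4/C5 syn).

**Step 9**
Reactants: 13 (2R,3R,4R)-1-[(tert-butyldimethylsilyl)oxy]-2-ethyl-4-methyloct-5-yn-3-ol
Product: 14 (2R,3R,4R)-1,3-bis[(tert-butyldimethylsilyl)oxy]-2-ethyl-4-methyloct-5-yne
Conditions: TBSOTf, 2,6-lutidine, CH2Cl2, 0 °C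
Reagents that add atoms: tert-butyldimethylsilyl triflate, CC(C)(C)[Si](C)(C)OS(=O)(=O)C(F)(F)F
Why: Silyl triflate silylation protects the hindered secondary C5 alcohol and adds bulk on the C7 side of the alkyne.

**Step 10**
Reactants: 15 phenylacetylene
Product: 17 [(E)-2-iodoethenyl]benzene, via alkenylzirconocene chloride 16 (not isolated)
Conditions: Cp2Zr(H)Cl, THF, rt; then I2, 0 °C
Reagents that add atoms: zirconocene chloride hydride, [H][Zr](Cl)(C1C=CC=C1)C1C=CC=C1 (only in intermediate 16); iodine, II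
Why: Syn-hydrozirconation of a terminal alkyne followed by iodinolysis with retention fixes the C11=C12 E geometry.

**Step 11**
Reactants: 17 [(E)-2-iodoethenyl]benzene; 18 ethynyltrimethylsilane
Product: 19 trimethyl[(3E)-4-phenylbut-3-en-1-yn-1-yl]silane
Conditions: PdCl2(PPh3)2 (2 mol %), CuI (4 mol %), Et3N, THF, rt
Reagents that add atoms: none
Why: Sonogashira coupling of a vinyl iodide proceeds at room temperature with retention of the alkene geometry.

**Step 12**
Reactants: 19 trimethyl[(3E)-4-phenylbut-3-en-1-yn-1-yl]silane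
Product: 20 [(1E)-but-1-en-3-yn-1-yl]benzene
Conditions: K2CO3 (20 mol %), MeOH, rt
Reagents that add atoms: none
Why: Base-catalysed methanolysis of the alkynyl C–Si bond is selective and mild.

**Step 13**
Reactants: 20 [(1E)-but-1-en-3-yn-1-yl]benzene; 21 iodoethane
Product: 22 2-[(1E,3E)-2-ethyl-4-phenylbuta-1,3-dien-1-yl]-4,4,5,5-tetramethyl-1,3,2-dioxaborolane
Conditions: CuCl (10 mol %), Xantphos (10 mol %), NaOt-Bu (1.5 equiv), B2pin2 (1.2 equiv), 21 (3 equiv), THF, rt
Reagents that add atoms: bis(pinacolato)diboron, CC1(C)OB(OC1(C)C)B1OC(C)(C)C(C)(C)O1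
Why: In this Cu-catalysed alkylboration of a terminal alkyne, syn-borylcupration puts boron on the terminal C9 and copper on the styryl-stabilised C10, and alkylation with retention leaves ethyl cis to boron (C9=C10 E).

**Step 14**
Reactants: 14 (2R,3R,4R)-1,3-bis[(tert-butyldimethylsilyl)oxy]-2-ethyl-4-methyloct-5-yne; 22 2-[(1E,3E)-2-ethyl-4-phenylbuta-1,3-dien-1-yl]-4,4,5,5-tetramethyl-1,3,2-dioxaborolane
Product: 23 (2R,3R,4R,5E,7E,9E)-1,3-bis[(tert-butyldimethylsilyl)oxy]-2,6,8-triethyl-4-methyl-10-phenyldeca-5,7,9-triene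
Conditions: Pd(Pt-Bu3)2 (5 mol %), 1-adamantanecarboxylic acid (30 mol %), H2O (3 equiv), 1,4-dioxane, 50 °C
Reagents that add atoms: none
Why: Proposed new method: a sterically steered Pd–H hydro-dienylation of an unactivated dialkyl alkyne with a dienyl pinacol boronate, in which AdCO2H protonates LPd(0) to LPd(H)(O2CAd), the alkyne (the best π-ligand present) inserts syn with the bulky t-Bu3P–Pd unit going to C8 next to the ethyl CH2 and H going to C7 next to the branched C6/C5-OTBS array, the Pd-bound carboxylate bridges to boron and transfers the dienyl group with retention, reductive elimination forges C8–C9 as the (7E,9E)-diene and water hydrolyses AdCO2Bpin to return the acid; the closest known reaction type is the Pd(0)/carboxylic acid hydroarylation and hydroalkenylation of alkynes with boronic acids, which has not been shown with purely steric regiocontrol on an α-branched dialkyl alkyne or with a 2,2-disubstituted dienyl-Bpin.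

**Step 15**
Reactants: 23 (2R,3R,4R,5E,7E,9E)-1,3-bis[(tert-butyldimethylsilyl)oxy]-2,6,8-triethyl-4-methyl-10-phenyldeca-5,7,9-triene
Product: 24 (2R,3R,4R,5E,7E,9E)-3-[(tert-butyldimethylsilyl)oxy]-2,6,8-triethyl-4-methyl-10-phenyldeca-5,7,9-trien-1-ol
Conditions: HF·pyridine, pyridine, THF, 0 °C
Reagents that add atoms: none
Why: In this selective desilylation the primary TBS ether is cleaved much faster than the C5 TBS ether, which is flanked by two branched carbons, and the buffered medium spares the triene.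

**Step 16**
Reactants: 24 (2R,3R,4R,5E,7E,9E)-3-[(tert-butyldimethylsilyl)oxy]-2,6,8-triethyl-4-methyl-10-phenyldeca-5,7,9-trien-1-ol
Product: 25 (2S,3R,4R,5E,7E,9E)-3-[(tert-butyldimethylsilyl)oxy]-2,6,8-triethyl-4-methyl-10-phenyldeca-5,7,9-trienal
Conditions: DMP, NaHCO3, CH2Cl2, 0 °C to rt
Reagents that add atoms: none
Why: Buffered Dess–Martin oxidation leaves the triene, the silyl ether and the α-centre C4 intact (the descriptor changes only through CIP ranking).

**Step 17**
Reactants: 26 1-bromopropane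
Product: 27 triphenyl(propyl)phosphonium bromide
Conditions: PPh3, toluene, reflux
Reagents that add atoms: triphenylphosphine, c1ccc(cc1)P(c1ccccc1)c1ccccc1
Why: SN2 quaternisation of PPh3 by a primary bromide gives the crystalline salt.

**Step 18**
Reactants: 27 triphenyl(propyl)phosphonium bromide; 28 methyl formate
Product: 30 2-(triphenyl-λ5-phosphanylidene)butanal, via propylidene ylide 29 (not isolated)
Conditions: KOt-Bu (2.1 equiv), THF, 0 °C; then 28, 0 °C to rt
Reagents that add atoms: none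
Why: C-Formylation of a non-stabilised ylide with a formate ester, with the second equivalent of base taking off the acidic proton, gives the stabilised formyl ylide.

**Step 19**
Reactants: 25 (2S,3R,4R,5E,7E,9E)-3-[(tert-butyldimethylsilyl)oxy]-2,6,8-triethyl-4-methyl-10-phenyldeca-5,7,9-trienal; 30 2-(triphenyl-λ5-phosphanylidene)butanal
Product: 32 (1R,2R,3R,3aS,4S,5R,7aS)-2-[(tert-butyldimethylsilyl)oxy]-3,4,5,7-tetraethyl-1-methyl-5-[(E)-2-phenylethenyl]-2,3,3a,4,5,7a-hexahydro-1H-indene-4-carbaldehyde (trans-fused), via tetraenal 31 (not isolated)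
Conditions: 30 (2 equiv), BHT (cat.), toluene, 90 °C
Reagents that add atoms: none
Why: Wittig olefination with the stabilised ylide gives the (E)-2-ethyl enal, which undergoes an endo (CHO under the diene) intramolecular Diels–Alder reaction in the same pot, where A(1,3) strain holds C6–H next to the C8 ethyl group and C4–H next to the C2 ethyl group so that only one diene face and one dienophile face can meet, setting C2 (S), C3 (S), C7 (S) and C10 (R) together with the trans ring fusion.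

**Step 20**
Reactants: 32 the bicyclic aldehyde of step 19
Product: 33 (1R,2R,3R,3aS,4S,5R,7aS)-2-[(tert-butyldimethylsilyl)oxy]-3,4,5,7-tetraethyl-1-methyl-5-[(E)-2-phenylethenyl]-2,3,3a,4,5,7a-hexahydro-1H-indene-4-carboxylic acid
Conditions: NaClO2, NaH2PO4, 2-methyl-2-butene, t-BuOH/H2O, rt
Reagents that add atoms: sodium chlorite, [Na+].[O-]Cl=O
Why: Pinnick oxidation works on hindered non-enolisable aldehydes, and the scavenger protects the two alkenes from HOCl.

**Step 21**
Reactants: 33 the silyloxy acid of step 20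
Product: 34 (1R,2R,3R,3aS,4S,5R,7aS)-3,4,5,7-tetraethyl-2-hydroxy-1-methyl-5-[(E)-2-phenylethenyl]-2,3,3a,4,5,7a-hexahydro-1H-indene-4-carboxylic acid
Conditions: 48 % aq HF, MeCN, rt
Reagents that add atoms: none
Why: Fluoride-driven desilylation frees the C5 alcohol, and lactonisation is geometrically impossible because C2 is pseudo-equatorial on the trans-fused cyclopentane.

**Step 22**
Reactants: 34 the hydroxy acid of step 21
Product: 35 (1R,3R,3aS,4S,5R,7aS)-3,4,5,7-tetraethyl-1-methyl-2-oxo-5-[(E)-2-phenylethenyl]-2,3,3a,4,5,7a-hexahydro-1H-indene-4-carboxylic acid (target)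
Conditions: DMP, CH2Cl2, rt
Reagents that add atoms: none
Why: Dess–Martin oxidation of the secondary alcohol tolerates the free acid, and C4 and C6 already have the thermodynamically preferred configuration (each alkyl group trans to the neighbouring ring bond), so there is no drive to epimerise.

**Compound list**
1 | butanoyl chloride | CCCC(=O)Cl | starting material
2 | (4S)-4-benzyl-3-butanoyl-1,3-oxazolidin-2-one | CCCC(=O)N1C(=O)OC[C@@H]1Cc1ccccc1 | intermediate
3 | 1,3,5-trioxane | C1OCOCO1 | starting material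
4 | trichlorotitanium (Z)-enolate of 2 | CC/C=C(\O[Ti](Cl)(Cl)Cl)N1C(=O)OC[C@@H]1Cc1ccccc1 | intermediate
5 | (4S)-4-benzyl-3-[(2R)-2-(hydroxymethyl)butanoyl]-1,3-oxazolidin-2-one | CC[C@H](CO)C(=O)N1C(=O)OC[C@@H]1Cc1ccccc1 | intermediate
6 | (4S)-4-benzyl-3-[(2R)-2-(TBSO-methyl)butanoyl]-1,3-oxazolidin-2-one | CC[C@H](CO[Si](C)(C)C(C)(C)C)C(=O)N1C(=O)OC[C@@H]1Cc1ccccc1 | intermediate
7 | (2S)-2-(TBSO-methyl)butan-1-ol | CC[C@H](CO[Si](C)(C)C(C)(C)C)CO | intermediate
8 | (2R)-2-(TBSO-methyl)butanal | CC[C@H](CO[Si](C)(C)C(C)(C)C)C=O | intermediate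
9 | hex-3-yn-2-one | CCC#CC(C)=O | starting material
10 | (2S)-hex-3-yn-2-ol | CCC#C[C@H](C)O | intermediate
11 | (2S)-hex-3-yn-2-yl methanesulfonate | CCC#C[C@H](C)OS(C)(=O)=O | intermediate
12 | (M)-ethyl(hexa-3,4-dien-3-yl)zinc | [H]C(C)=[C@@]=C(CC)[Zn]CC | intermediate
13 | (2R,3R,4R)-1-(TBSO)-2-ethyl-4-methyloct-5-yn-3-ol | CCC#C[C@@H](C)[C@@H](O)[C@H](CC)CO[Si](C)(C)C(C)(C)C | intermediate
14 | (2R,3R,4R)-1,3-bis(TBSO)-2-ethyl-4-methyloct-5-yne | CCC#C[C@@H](C)[C@@H](O[Si](C)(C)C(C)(C)C)[C@H](CC)CO[Si](C)(C)C(C)(C)C | intermediate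
15 | phenylacetylene | C#Cc1ccccc1 | starting material
16 | chloro[(E)-2-phenylethenyl]zirconocene | Cl[Zr](/C=C/c1ccccc1)(C1C=CC=C1)C1C=CC=C1 | intermediate
17 | [(E)-2-iodoethenyl]benzene | I/C=C/c1ccccc1 | intermediate
18 | ethynyltrimethylsilane | C#C[Si](C)(C)C | starting material
19 | trimethyl[(3E)-4-phenylbut-3-en-1-yn-1-yl]silane | C[Si](C)(C)C#C/C=C/c1ccccc1 | intermediate
20 | [(1E)-but-1-en-3-yn-1-yl]benzene | C#C/C=C/c1ccccc1 | intermediate
21 | iodoethane | CCI | starting material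
22 | 2-[(1E,3E)-2-ethyl-4-phenylbuta-1,3-dien-1-yl]-4,4,5,5-tetramethyl-1,3,2-dioxaborolane | c1ccccc1/C=C/C(CC)=C/B1OC(C)(C)C(C)(C)O1 | intermediate
23 | (2R,3R,4R,5E,7E,9E)-1,3-bis(TBSO)-2,6,8-triethyl-4-methyl-10-phenyldeca-5,7,9-triene | c1ccccc1/C=C/C(CC)=C/C(CC)=C/[C@@H](C)[C@@H](O[Si](C)(C)C(C)(C)C)[C@H](CC)CO[Si](C)(C)C(C)(C)C | intermediate
24 | (2R,3R,4R,5E,7E,9E)-3-(TBSO)-2,6,8-triethyl-4-methyl-10-phenyldeca-5,7,9-trien-1-ol | c1ccccc1/C=C/C(CC)=C/C(CC)=C/[C@@H](C)[C@@H](O[Si](C)(C)C(C)(C)C)[C@H](CC)CO | intermediate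
25 | (2S,3R,4R,5E,7E,9E)-3-(TBSO)-2,6,8-triethyl-4-methyl-10-phenyldeca-5,7,9-trienal | c1ccccc1/C=C/C(CC)=C/C(CC)=C/[C@@H](C)[C@@H](O[Si](C)(C)C(C)(C)C)[C@H](CC)C=O | intermediate
26 | 1-bromopropane | CCCBr | starting material
27 | triphenyl(propyl)phosphonium bromide | CCC[P+](c1ccccc1)(c1ccccc1)c1ccccc1.[Br-] | intermediate
28 | methyl formate | COC=O | starting material
29 | propylidene(triphenyl)-λ5-phosphane | CCC=P(c1ccccc1)(c1ccccc1)c1ccccc1 | intermediate
30 | 2-(triphenyl-λ5-phosphanylidene)butanal | CCC(C=O)=P(c1ccccc1)(c1ccccc1)c1ccccc1 | intermediate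
31 | (2E,4R,5R,6R,7E,9E,11E)-5-(TBSO)-2,4,8,10-tetraethyl-6-methyl-12-phenyldodeca-2,7,9,11-tetraenal | c1ccccc1/C=C/C(CC)=C/C(CC)=C/[C@@H](C)[C@@H](O[Si](C)(C)C(C)(C)C)[C@H](CC)/C=C(CC)/C=O | intermediate
32 | (1R,2R,3R,3aS,4S,5R,7aS)-2-(TBSO)-3,4,5,7-tetraethyl-1-methyl-5-[(E)-2-phenylethenyl]-2,3,3a,4,5,7a-hexahydro-1H-indene-4-carbaldehyde | CCC1=C[C@](/C=C/c2ccccc2)(CC)[C@@](CC)(C=O)[C@H]2[C@H]1[C@@H](C)[C@@H](O[Si](C)(C)C(C)(C)C)[C@@H]2CC | intermediate
33 | (1R,2R,3R,3aS,4S,5R,7aS)-2-(TBSO)-3,4,5,7-tetraethyl-1-methyl-5-[(E)-2-phenylethenyl]-2,3,3a,4,5,7a-hexahydro-1H-indene-4-carboxylic acid | CCC1=C[C@](/C=C/c2ccccc2)(CC)[C@@](CC)(C(=O)O)[C@H]2[C@H]1[C@@H](C)[C@@H](O[Si](C)(C)C(C)(C)C)[C@@H]2CC | intermediate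
34 | (1R,2R,3R,3aS,4S,5R,7aS)-3,4,5,7-tetraethyl-2-hydroxy-1-methyl-5-[(E)-2-phenylethenyl]-2,3,3a,4,5,7a-hexahydro-1H-indene-4-carboxylic acid | CCC1=C[C@](/C=C/c2ccccc2)(CC)[C@@](CC)(C(=O)O)[C@H]2[C@H]1[C@@H](C)[C@@H](O)[C@@H]2CC | intermediate
35 | (1R,3R,3aS,4S,5R,7aS)-3,4,5,7-tetraethyl-1-methyl-2-oxo-5-[(E)-2-phenylethenyl]-2,3,3a,4,5,7a-hexahydro-1H-indene-4-carboxylic acid | CCC1=C[C@](/C=C/c2ccccc2)(CC)[C@@](CC)(C(=O)O)[C@H]2[C@H]1[C@@H](C)C(=O)[C@@H]2CC | target

**Totals**
- Total step count: 22.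
- Longest linear sequence: 14 (steps 1–5, 8, 9, 14–16, 19–22).

**Three steps most likely to fail**

Step 14 (the proposed new hydro-dienylation). The risks are insufficient C8/C7 regiocontrol, Pd–H attack on the dienes, and protodeboronation. The fallback uses known chemistry and sets out from 14. Pd-catalysed syn-hydrostannation (Bu3SnH, PdCl2(PPh3)2, THF, 0 °C) places tin on the less hindered C8 and gives the (E)-C8 vinylstannane F1, and the minor C7 isomer is removed by chromatography. Iodine in CH2Cl2 at 0 °C converts it with retention into the (E)-C8 vinyl iodide F2. Suzuki–Miyaura coupling of F2 with 22 (Pd(PPh3)4, aq NaOH, THF, rt) comes back to the route at 23.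

Step 13 (ethylboration of the terminal enyne). The risks are slow capture of the alkenylcopper by iodoethane and competing protoboration. The fallback sets out from 20. Syn-bromoboration with BBr3 (CH2Cl2, –78 °C) gives the (1Z,3E)-2-bromodienyl dibromoborane F3. Pinacol turns it into the (1Z,3E)-2-bromodienyl pinacol boronate F4. Negishi coupling of its C–Br bond with Et2Zn (PdCl2(DPEphos), THF, 0 °C) goes with retention and leaves the C–B bond untouched. It comes back to the route at 22.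

Step 19 (Wittig/Diels–Alder cascade). The risks are a sluggish reaction of the formyl ylide with the branched aldehyde and eroded selectivity at 90 °C. The fallback sets out from 25 and separates olefination from cycloaddition.
- Methyl 2-bromobutanoate and PPh3 give the (1-methoxy-1-oxobutan-2-yl)triphenylphosphonium bromide F5.
- Aqueous NaOH then gives the more reactive ester ylide methyl 2-(triphenyl-λ5-phosphanylidene)butanoate F6.
- Wittig reaction of F6 with 25 (CH2Cl2, 40 °C) gives the (2E)-tetraenoate methyl ester F7.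
- DIBAL-H (CH2Cl2, –78 °C) gives the tetraenyl allylic alcohol F8.
- MnO2 (CH2Cl2, rt) releases tetraenal 31 at room temperature. There it cyclises on standing, or with Me2AlCl at –40 °C, and the route is rejoined at 32.

**Further compounds**
F1 | step 14 | tributyl[(3E,5R,6R,7R)-6-(TBSO)-7-(TBSO-methyl)-5-methylnon-3-en-3-yl]stannane | CCCC[Sn](CCCC)(CCCC)/C(CC)=C/[C@@H](C)[C@@H](O[Si](C)(C)C(C)(C)C)[C@H](CC)CO[Si](C)(C)C(C)(C)C
F2 | step 14 | (3E,5R,6R,7R)-6-(TBSO)-7-(TBSO-methyl)-3-iodo-5-methylnon-3-ene | I/C(CC)=C/[C@@H](C)[C@@H](O[Si](C)(C)C(C)(C)C)[C@H](CC)CO[Si](C)(C)C(C)(C)C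
F3 | step 13 | dibromo[(1Z,3E)-2-bromo-4-phenylbuta-1,3-dien-1-yl]borane | c1ccccc1/C=C/C(Br)=C/B(Br)Br
F4 | step 13 | 2-[(1Z,3E)-2-bromo-4-phenylbuta-1,3-dien-1-yl]-4,4,5,5-tetramethyl-1,3,2-dioxaborolane | c1ccccc1/C=C/C(Br)=C/B1OC(C)(C)C(C)(C)O1
F5 | step 19 | (1-methoxy-1-oxobutan-2-yl)triphenylphosphonium bromide | CCC(C(=O)OC)[P+](c1ccccc1)(c1ccccc1)c1ccccc1.[Br-]
F6 | step 19 | methyl 2-(triphenyl-λ5-phosphanylidene)butanoate | CCC(C(=O)OC)=P(c1ccccc1)(c1ccccc1)c1ccccc1
F7 | step 19 | methyl (2E,4R,5R,6R,7E,9E,11E)-5-(TBSO)-2,4,8,10-tetraethyl-6-methyl-12-phenyldodeca-2,7,9,11-tetraenoate | c1ccccc1/C=C/C(CC)=C/C(CC)=C/[C@@H](C)[C@@H](O[Si](C)(C)C(C)(C)C)[C@H](CC)/C=C(CC)/C(=O)OC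
F8 | step 19 | (2E,4R,5R,6R,7E,9E,11E)-5-(TBSO)-2,4,8,10-tetraethyl-6-methyl-12-phenyldodeca-2,7,9,11-tetraen-1-ol | c1ccccc1/C=C/C(CC)=C/C(CC)=C/[C@@H](C)[C@@H](O[Si](C)(C)C(C)(C)C)[C@H](CC)/C=C(CC)/CO
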